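**Plan**

- Cuts: the lactone is traced back (C5 carbinol to ketone, C2 lactone to lactol) to a pyranone lactol, whose O1–C2 bond and six-membered ring are undone by a retro-Achmatowicz step to a 2-furylcarbinol. Further cuts are C5–C6 (furyl anion + C6 aldehyde), flavanone C2–phenyl (chromone + phenylboronic acid), ring C (acetyl + one-carbon unit on ring A) and C8–phenyl (coumarin + phenylboronic acid).
- Enabling feature: the 5-hydroxy-5,6-dihydro-2H-pyran-2-one ring (O1, C2 carbonyl, C3=C4, C5 carbinol, C6) is an oxidised furan. C2–C5 map onto a 2-furyl group on carbinol carbon C6, and the C6 hydroxyl becomes O1.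
- Forward order: ring A with a coumarin lactone carrying C6–C8 comes first. The lactone is opened by reduction, ring C is built (chromone, then flavanone), the C6 aldehyde is released and the furan added. The pyranone ring arises last by ring expansion, followed by oxidation, reduction and deprotection.
- Stereochemistry: C8 from a catalyst-controlled rhodium conjugate phenylation of the coumarin; C7 from trans-selective enolate hydroxylation (substrate control); flavanone C2 from a catalyst-controlled rhodium conjugate phenylation of the chromone; C6 from chelation-controlled furyl addition; C5 from hydride attack anti to the C6 side chain.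

Key step: step 16

Numbering remark: lactone atoms O1, C2–C6 and side-chain atoms C7 (carbinol) and C8 (benzylic) are numbered as in the target; flavanone atoms carry their usual chromanone numbers.

Assumption: the two chiral rhodium catalysts (steps 3 and 12) are taken to show, on these substituted substrates, the facial preference known for the parent coumarin and chromone (phenyl to the re face of the β-carbon with the (S)-ligands); if the sense were opposite, the mirror-image ligand would be used.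

**Route**

Step 1
Reactants: 1 5,7-dihydroxycoumarin
Product: 2 7-(benzyloxy)-5-hydroxycoumarin
Conditions: BnBr (1.0 equiv), K2CO3, acetone, 0 °C → rt
Reagents that add atoms: benzyl bromide, BrCc1ccccc1
Why: Williamson ether synthesis on the more acidic and less hindered 7-hydroxyl (the 5-hydroxyl is peri to C4–H), so one equivalent of benzyl bromide should give mainly the 7-ether, marking the oxygen that later becomes the flavanone ring oxygen; the bis-ether is removed by chromatography.

Step 2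
Reactants: 2 7-(benzyloxy)-5-hydroxycoumarin
Product: 3 7-(benzyloxy)-5-(methoxymethoxy)coumarin
Conditions: MOMCl, K2CO3, acetone, 50 °C
Reagents that add atoms: chloromethyl methyl ether, COCCl
Why: O-alkylation of the remaining phenoxide (MOM protection) gives an acetal that should withstand the basic, hydridic and organometallic steps ahead and later directs ring lithiation.

Step 3
Reactants: 3 7-(benzyloxy)-5-(methoxymethoxy)coumarin; 4 phenylboronic acid
Product: 5 (4S)-7-(benzyloxy)-5-(methoxymethoxy)-4-phenylchroman-2-one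
Conditions: Rh(acac)(C2H4)2 (3 mol %), (S)-Segphos (3.3 mol %), PhB(OH)2 (5 equiv), dioxane/H2O 10:1, 60 °C
Reagents that add atoms: phenylboronic acid (4), OB(O)c1ccccc1
Why: Hayashi–Miyaura asymmetric 1,4-addition of an arylboronic acid to a coumarin, in which the (S)-Segphos–rhodium–phenyl species inserts the C3=C4 bond from the C4 re face and sets the (4S) benzylic centre (C8 of the target) under catalyst control.

Step 4
Reactants: 5 (4S)-7-(benzyloxy)-5-(methoxymethoxy)-4-phenylchroman-2-one
Product: 7 (3R,4S)-7-(benzyloxy)-3-hydroxy-5-(methoxymethoxy)-4-phenylchroman-2-one, via potassium lactone enolate 6 (not isolated)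
Conditions: KN(SiMe3)2, THF, −78 °C; then 2-(phenylsulfonyl)-3-phenyloxaziridine, −78 °C; aq NH4Cl
Reagents that add atoms: 2-(phenylsulfonyl)-3-phenyloxaziridine, O=S(=O)(N1OC1c1ccccc1)c1ccccc1
Why: Davis oxidation of the lactone enolate, in which the pseudo-axial 4-phenyl group (held axial by the peri 5-OMOM group) blocks one face, so oxygen should enter anti to it and give the 3,4-trans hydroxy lactone, setting C7 by substrate control.

Step 5
Reactants: 7 (3R,4S)-7-(benzyloxy)-3-hydroxy-5-(methoxymethoxy)-4-phenylchroman-2-one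
Product: 8 (3R,4S)-7-(benzyloxy)-3,5-bis(methoxymethoxy)-4-phenylchroman-2-one
Conditions: MOMCl, i-Pr2NEt, Bu4NI (cat.), CH2Cl2, 0 → 40 °C
Reagents that add atoms: chloromethyl methyl ether, COCCl
Why: MOM ether formation under mild amine base installs the chelating α-alkoxy group needed for the later Grignard addition and should not disturb the thermodynamically preferred trans lactone.

Step 6
Reactants: 8 (3R,4S)-7-(benzyloxy)-3,5-bis(methoxymethoxy)-4-phenylchroman-2-one
Product: 9 (2R,3S)-3-[4-(benzyloxy)-2-hydroxy-6-(methoxymethoxy)phenyl]-2-(methoxymethoxy)-3-phenylpropan-1-ol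
Conditions: LiAlH4, THF, 0 °C; aq NaOH work-up
Reagents that add atoms: none
Why: LiAlH4 reduction of the aryl lactone to the primary alcohol (C6) and the free phenol leaves the acetals, the benzyl ether and both stereocentres untouched.

Step 7
Reactants: 9 (2R,3S)-3-[4-(benzyloxy)-2-hydroxy-6-(methoxymethoxy)phenyl]-2-(methoxymethoxy)-3-phenylpropan-1-ol
Product: 10 (2R,3S)-3-[4-(benzyloxy)-2,6-bis(methoxymethoxy)phenyl]-2-(methoxymethoxy)-3-phenylpropan-1-ol
Conditions: MOMCl (1.1 equiv), K2CO3, acetone, 0 °C → rt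
Reagents that add atoms: chloromethyl methyl ether, COCCl
Why: chemoselective O-alkylation of the phenoxide (carbonate deprotonates the phenol, not the alcohol) makes the two oxygens flanking the side chain identical, so the two free ring positions become constitutionally equivalent.

Step 8
Reactants: 10 (2R,3S)-3-[4-(benzyloxy)-2,6-bis(methoxymethoxy)phenyl]-2-(methoxymethoxy)-3-phenylpropan-1-ol
Product: 11 tert-butyl{[(2R,3S)-3-[4-(benzyloxy)-2,6-bis(methoxymethoxy)phenyl]-2-(methoxymethoxy)-3-phenylpropyl]oxy}diphenylsilane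
Conditions: TBDPSCl, imidazole, DMF, rt
Reagents that add atoms: tert-butyl(chloro)diphenylsilane, CC(C)(C)[Si](Cl)(c1ccccc1)c1ccccc1
Why: silyl ether formation at the primary alcohol; TBDPS is chosen to survive butyllithium, hydrogenolysis and the mildly acidic chromone closure.

Step 9
Reactants: 11 tert-butyl{[(2R,3S)-3-[4-(benzyloxy)-2,6-bis(methoxymethoxy)phenyl]-2-(methoxymethoxy)-3-phenylpropyl]oxy}diphenylsilane
Product: 13 1-{6-(benzyloxy)-3-[(1S,2R)-3-[(tert-butyldiphenylsilyl)oxy]-2-(methoxymethoxy)-1-phenylpropyl]-2,4-bis(methoxymethoxy)phenyl}ethan-1-one, via aryllithium 12 (not isolated)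
Conditions: n-BuLi (1.2 equiv), TMEDA, THF, −20 → 0 °C; then MeC(O)N(OMe)Me, −78 °C → rt; aq NH4Cl
Reagents that add atoms: N-methoxy-N-methylacetamide, CC(=O)N(C)OC
Why: directed ortho-metalation at the ring C–H flanked by OMOM and OBn, then acylation of the aryllithium with a Weinreb amide; the two available positions are equivalent, and kinetically favoured ring lithiation at low temperature should outrun deprotonation of the hindered benzhydryl C–H.

Step 10
Reactants: 13 1-{6-(benzyloxy)-3-[(1S,2R)-3-[(tert-butyldiphenylsilyl)oxy]-2-(methoxymethoxy)-1-phenylpropyl]-2,4-bis(methoxymethoxy)phenyl}ethan-1-one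
Product: 14 1-{3-[(1S,2R)-3-[(tert-butyldiphenylsilyl)oxy]-2-(methoxymethoxy)-1-phenylpropyl]-6-hydroxy-2,4-bis(methoxymethoxy)phenyl}ethan-1-one
Conditions: H2 (1 atm), 10% Pd/C, EtOAc, rt
Reagents that add atoms: none
Why: hydrogenolysis of the aryl benzyl ether frees only the phenol para to the side chain and so fixes the regiochemistry of ring C closure (chain at C6 of the flavanone); the hindered aryl ketone, silyl ether and acetals should be inert.

Step 11
Reactants: 14 1-{3-[(1S,2R)-3-[(tert-butyldiphenylsilyl)oxy]-2-(methoxymethoxy)-1-phenylpropyl]-6-hydroxy-2,4-bis(methoxymethoxy)phenyl}ethan-1-one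
Product: 16 6-[(1S,2R)-3-[(tert-butyldiphenylsilyl)oxy]-2-(methoxymethoxy)-1-phenylpropyl]-5,7-bis(methoxymethoxy)-4H-chromen-4-one, via dimethylamino enone 15 (not isolated)
Conditions: Me2NCH(OMe)2, toluene, 90 °C; then AcOH, 50 °C
Reagents that add atoms: N,N-dimethylformamide dimethyl acetal, COC(OC)N(C)C
Why: enaminone formation followed by acid-promoted intramolecular addition–elimination (the standard chromone synthesis from 2-hydroxyacetophenones); acetic acid is expected to expel dimethylamine yet be too weak to cleave the aryl MOM ethers.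

Step 12
Reactants: 16 6-[(1S,2R)-3-[(tert-butyldiphenylsilyl)oxy]-2-(methoxymethoxy)-1-phenylpropyl]-5,7-bis(methoxymethoxy)-4H-chromen-4-one; 4 phenylboronic acid
Product: 17 (2S)-6-[(1S,2R)-3-[(tert-butyldiphenylsilyl)oxy]-2-(methoxymethoxy)-1-phenylpropyl]-5,7-bis(methoxymethoxy)-2-phenylchroman-4-one
Conditions: [RhOH(cod)]2 (2 mol %), (S)-MeO-F12-BIPHEP [(S)-2,2'-bis{bis(3,4,5-trifluorophenyl)phosphino}-6,6'-dimethoxybiphenyl, 4.4 mol %], PhB(OH)2 (3 equiv), toluene/H2O, 30 °C
Reagents that add atoms: phenylboronic acid (4), OB(O)c1ccccc1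
Why: rhodium-catalysed asymmetric 1,4-addition of an arylboronic acid to a chromone, in which the electron-poor (S)-bisphosphine complex delivers phenyl to the C2 re face and sets the (2S) flavanone centre by catalyst control, independent of the remote side-chain centres and without 1,2-addition to the product ketone.

Step 13
Reactants: 17 (2S)-6-[(1S,2R)-3-[(tert-butyldiphenylsilyl)oxy]-2-(methoxymethoxy)-1-phenylpropyl]-5,7-bis(methoxymethoxy)-2-phenylchroman-4-one
Product: 18 (2S)-6-[(1S,2R)-3-hydroxy-2-(methoxymethoxy)-1-phenylpropyl]-5,7-bis(methoxymethoxy)-2-phenylchroman-4-one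
Conditions: HF·pyridine, pyridine, THF, 0 °C → rt
Reagents that add atoms: none
Why: fluoride-mediated desilylation under buffered, non-basic conditions, so the flavanone is not opened by retro-oxa-Michael reaction and the MOM acetals stay in place.

Step 14
Reactants: 18 (2S)-6-[(1S,2R)-3-hydroxy-2-(methoxymethoxy)-1-phenylpropyl]-5,7-bis(methoxymethoxy)-2-phenylchroman-4-one
Product: 19 (2R,3S)-3-[(2S)-5,7-bis(methoxymethoxy)-4-oxo-2-phenylchroman-6-yl]-2-(methoxymethoxy)-3-phenylpropanal
Conditions: Dess–Martin periodinane, CH2Cl2, 0 °C → rt; used directly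
Reagents that add atoms: none
Why: Dess–Martin oxidation of the primary alcohol under non-basic conditions should preserve the α-alkoxy centre C7 and leave the flavanone untouched.

Step 15
Reactants: 19 (2R,3S)-3-[(2S)-5,7-bis(methoxymethoxy)-4-oxo-2-phenylchroman-6-yl]-2-(methoxymethoxy)-3-phenylpropanal; 20 furan
Product: 23 (2S)-6-[(1S,2R,3S)-3-(furan-2-yl)-3-hydroxy-2-(methoxymethoxy)-1-phenylpropyl]-5,7-bis(methoxymethoxy)-2-phenylchroman-4-one, via 2-furyllithium 21 (not isolated), via 2-furylmagnesium bromide 22 (not isolated)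
Conditions: furan (slight excess over base), n-BuLi, THF, 0 °C; MgBr2·OEt2, 0 °C; then added (1.3 equiv) to 19 precomplexed with MgBr2·OEt2, CH2Cl2, −78 °C; aq NH4Cl
Reagents that add atoms: furan (20), c1ccoc1
Why: chelation-controlled Grignard addition (Cram chelate model), in which magnesium bridges the aldehyde and MOM oxygens and furyl attacks the face away from the diarylmethyl group to give the 6,7-syn (6S) carbinol; the aldehyde should react far faster at −78 °C than the hindered, electron-rich flavanone ketone.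

Step 16
Reactants: 23 (2S)-6-[(1S,2R,3S)-3-(furan-2-yl)-3-hydroxy-2-(methoxymethoxy)-1-phenylpropyl]-5,7-bis(methoxymethoxy)-2-phenylchroman-4-one
Product: 25 (2S)-6-[(1S,2R)-2-[(2S)-6-hydroxy-3-oxo-3,6-dihydro-2H-pyran-2-yl]-2-(methoxymethoxy)-1-phenylethyl]-5,7-bis(methoxymethoxy)-2-phenylchroman-4-one (both anomers at the lactol carbon), via Z-enedione aldehyde 24 (not isolated)
Conditions: VO(acac)2 (5 mol %), t-BuOOH (1.5 equiv, in decane), CH2Cl2, 0 °C → rt
Reagents that add atoms: tert-butyl hydroperoxide, CC(C)(C)OO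
Why: The vanadium alkoxide formed at the C6 hydroxyl delivers the peroxide oxygen to the adjacent furan C=C bond; the resulting epoxyfuran opens to the (Z)-ene-dione 24, whose C6 hydroxyl adds to the aldehyde carbon to give the hemiacetal. The closest known reaction type is the Achmatowicz rearrangement of 2-furylcarbinols to 6-hydroxy-2H-pyran-3(6H)-ones. The six-membered ring closes by 6-exo-trig attack of the hydroxyl oxygen on the aldehyde carbonyl (O1–C2 bond), the Z geometry inherited from the furan holding the two ends within reach. No controlled stereocentre is created: C6 is not a reacting centre and keeps its configuration, and the lactol carbon forms as an anomer mixture that is erased in step 17. The step needs oxidation of the furan in preference to ring A, the flavanone ketone and the acetals; hydroxyl direction of the vanadium peroxide to the neighbouring, most electron-rich π system secures this, while the acylated, fully O-alkylated ring A is a much poorer donor.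

Step 17
Reactants: 25 (2S)-6-[(1S,2R)-2-[(2S)-6-hydroxy-3-oxo-3,6-dihydro-2H-pyran-2-yl]-2-(methoxymethoxy)-1-phenylethyl]-5,7-bis(methoxymethoxy)-2-phenylchroman-4-one
Product: 26 (6S)-6-[(1R,2S)-2-[(2S)-5,7-bis(methoxymethoxy)-4-oxo-2-phenylchroman-6-yl]-1-(methoxymethoxy)-2-phenylethyl]-2H-pyran-2,5(6H)-dione
Conditions: CrO3, H2SO4 (aq), acetone, 0 °C, short contact; used crude
Reagents that add atoms: none
Why: Jones oxidation of the lactol to the lactone, the usual follow-up to an Achmatowicz rearrangement, run briefly under acidic conditions that avoid enolisation of C6 next to the new ketone.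

Step 18
Reactants: 26 (6S)-6-[(1R,2S)-2-[(2S)-5,7-bis(methoxymethoxy)-4-oxo-2-phenylchroman-6-yl]-1-(methoxymethoxy)-2-phenylethyl]-2H-pyran-2,5(6H)-dione
Product: 27 (2S)-6-[(1S,2R)-2-[(2R,3S)-3-hydroxy-6-oxo-3,6-dihydro-2H-pyran-2-yl]-2-(methoxymethoxy)-1-phenylethyl]-5,7-bis(methoxymethoxy)-2-phenylchroman-4-one
Conditions: NaBH4, CeCl3·7H2O, MeOH/CH2Cl2, −78 °C
Reagents that add atoms: none
Why: Luche reduction, in which hydride adds 1,2 to the C5 ketone of the nearly planar ene-dione from the face opposite the C6 side chain to give the 5,6-cis (5S) alcohol; the far less electrophilic flavanone ketone should be left alone at −78 °C.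

Step 19
Reactants: 27 (2S)-6-[(1S,2R)-2-[(2R,3S)-3-hydroxy-6-oxo-3,6-dihydro-2H-pyran-2-yl]-2-(methoxymethoxy)-1-phenylethyl]-5,7-bis(methoxymethoxy)-2-phenylchroman-4-one
Product: 28 (2S)-5,7-dihydroxy-6-[(1S,2R)-2-hydroxy-2-[(2R,3S)-3-hydroxy-6-oxo-3,6-dihydro-2H-pyran-2-yl]-1-phenylethyl]-2-phenylchroman-4-one (CNP0136207.1)
Conditions: HCl (3 M aq), MeOH/THF, rt → 40 °C
Reagents that add atoms: none
Why: acid-catalysed acetal exchange in methanol removes the two aryl and the one alkyl MOM group, with formaldehyde trapped as dimethoxymethane, under conditions the unsaturated lactone and the flavanone should tolerate.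

**Compound list**

1 | 5,7-dihydroxycoumarin | O=C1C=Cc2c(O)cc(O)cc2O1 | starting material
2 | 7-(benzyloxy)-5-hydroxycoumarin | O=C1C=Cc2c(O)cc(OCc3ccccc3)cc2O1 | intermediate
3 | 7-(benzyloxy)-5-(methoxymethoxy)coumarin | O=C1C=Cc2c(OCOC)cc(OCc3ccccc3)cc2O1 | intermediate
4 | phenylboronic acid | OB(O)c1ccccc1 | starting material
5 | (4S)-7-(benzyloxy)-5-(methoxymethoxy)-4-phenylchroman-2-one | O=C1C[C@@H](c2ccccc2)c2c(OCOC)cc(OCc3ccccc3)cc2O1 | intermediate
6 | potassium enolate of lactone 5 | [K+].[O-]C1=C[C@@H](c2ccccc2)c2c(OCOC)cc(OCc3ccccc3)cc2O1 | intermediate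
7 | (3R,4S)-7-(benzyloxy)-3-hydroxy-5-(methoxymethoxy)-4-phenylchroman-2-one (3,4-trans) | O=C1[C@H](O)[C@@H](c2ccccc2)c2c(OCOC)cc(OCc3ccccc3)cc2O1 | intermediate
8 | (3R,4S)-7-(benzyloxy)-3,5-bis(methoxymethoxy)-4-phenylchroman-2-one | O=C1[C@H](OCOC)[C@@H](c2ccccc2)c2c(OCOC)cc(OCc3ccccc3)cc2O1 | intermediate
9 | (2R,3S)-3-[4-(benzyloxy)-2-hydroxy-6-(methoxymethoxy)phenyl]-2-(methoxymethoxy)-3-phenylpropan-1-ol | OC[C@H](OCOC)[C@@H](c1ccccc1)c1c(OCOC)cc(OCc2ccccc2)cc1O | intermediate
10 | (2R,3S)-3-[4-(benzyloxy)-2,6-bis(methoxymethoxy)phenyl]-2-(methoxymethoxy)-3-phenylpropan-1-ol | OC[C@H](OCOC)[C@@H](c1ccccc1)c1c(OCOC)cc(OCc2ccccc2)cc1OCOC | intermediate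
11 | TBDPS ether of 10 | CC(C)(C)[Si](c1ccccc1)(c1ccccc1)OC[C@H](OCOC)[C@@H](c1ccccc1)c1c(OCOC)cc(OCc2ccccc2)cc1OCOC | intermediate
12 | aryllithium from 11 (lithium between OBn and OMOM) | CC(C)(C)[Si](c1ccccc1)(c1ccccc1)OC[C@H](OCOC)[C@@H](c1ccccc1)c1c(OCOC)cc(OCc2ccccc2)c([Li])c1OCOC | intermediate
13 | 1-{6-(benzyloxy)-3-[(1S,2R)-3-[(tert-butyldiphenylsilyl)oxy]-2-(methoxymethoxy)-1-phenylpropyl]-2,4-bis(methoxymethoxy)phenyl}ethan-1-one | CC(C)(C)[Si](c1ccccc1)(c1ccccc1)OC[C@H](OCOC)[C@@H](c1ccccc1)c1c(OCOC)cc(OCc2ccccc2)c(C(C)=O)c1OCOC | intermediate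
14 | 1-{3-[(1S,2R)-3-[(tert-butyldiphenylsilyl)oxy]-2-(methoxymethoxy)-1-phenylpropyl]-6-hydroxy-2,4-bis(methoxymethoxy)phenyl}ethan-1-one | CC(C)(C)[Si](c1ccccc1)(c1ccccc1)OC[C@H](OCOC)[C@@H](c1ccccc1)c1c(OCOC)cc(O)c(C(C)=O)c1OCOC | intermediate
15 | (E)-3-(dimethylamino)prop-2-en-1-one derived from 14 | CC(C)(C)[Si](c1ccccc1)(c1ccccc1)OC[C@H](OCOC)[C@@H](c1ccccc1)c1c(OCOC)cc(O)c(C(=O)/C=C/N(C)C)c1OCOC | intermediate
16 | 6-[(1S,2R)-3-[(tert-butyldiphenylsilyl)oxy]-2-(methoxymethoxy)-1-phenylpropyl]-5,7-bis(methoxymethoxy)-4H-chromen-4-one | CC(C)(C)[Si](c1ccccc1)(c1ccccc1)OC[C@H](OCOC)[C@@H](c1ccccc1)c1c(OCOC)cc2occc(=O)c2c1OCOC | intermediate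
17 | (2S)-6-[(1S,2R)-3-[(tert-butyldiphenylsilyl)oxy]-2-(methoxymethoxy)-1-phenylpropyl]-5,7-bis(methoxymethoxy)-2-phenylchroman-4-one | CC(C)(C)[Si](c1ccccc1)(c1ccccc1)OC[C@H](OCOC)[C@@H](c1ccccc1)c1c(OCOC)cc2c(c1OCOC)C(=O)C[C@@H](c1ccccc1)O2 | intermediate
18 | (2S)-6-[(1S,2R)-3-hydroxy-2-(methoxymethoxy)-1-phenylpropyl]-5,7-bis(methoxymethoxy)-2-phenylchroman-4-one | OC[C@H](OCOC)[C@@H](c1ccccc1)c1c(OCOC)cc2c(c1OCOC)C(=O)C[C@@H](c1ccccc1)O2 | intermediate
19 | (2R,3S)-3-[(2S)-5,7-bis(methoxymethoxy)-4-oxo-2-phenylchroman-6-yl]-2-(methoxymethoxy)-3-phenylpropanal | O=C[C@H](OCOC)[C@@H](c1ccccc1)c1c(OCOC)cc2c(c1OCOC)C(=O)C[C@@H](c1ccccc1)O2 | intermediate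
20 | furan | c1ccoc1 | starting material
21 | 2-furyllithium | [Li]c1ccco1 | intermediate
22 | 2-furylmagnesium bromide | Br[Mg]c1ccco1 | intermediate
23 | (2S)-6-[(1S,2R,3S)-3-(furan-2-yl)-3-hydroxy-2-(methoxymethoxy)-1-phenylpropyl]-5,7-bis(methoxymethoxy)-2-phenylchroman-4-one | O[C@H](c1ccco1)[C@H](OCOC)[C@@H](c1ccccc1)c1c(OCOC)cc2c(c1OCOC)C(=O)C[C@@H](c1ccccc1)O2 | intermediate
24 | (2Z,5S,6R,7S)-7-[(2S)-5,7-bis(methoxymethoxy)-4-oxo-2-phenylchroman-6-yl]-5-hydroxy-6-(methoxymethoxy)-4-oxo-7-phenylhept-2-enal | O[C@H](C(=O)/C=C\C=O)[C@H](OCOC)[C@@H](c1ccccc1)c1c(OCOC)cc2c(c1OCOC)C(=O)C[C@@H](c1ccccc1)O2 | intermediate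
25 | (2S)-6-[(1S,2R)-2-[(2S)-6-hydroxy-3-oxo-3,6-dihydro-2H-pyran-2-yl]-2-(methoxymethoxy)-1-phenylethyl]-5,7-bis(methoxymethoxy)-2-phenylchroman-4-one (anomer mixture) | OC1C=CC(=O)[C@@H](O1)[C@H](OCOC)[C@@H](c1ccccc1)c1c(OCOC)cc2c(c1OCOC)C(=O)C[C@@H](c1ccccc1)O2 | intermediate
26 | (6S)-6-[(1R,2S)-2-[(2S)-5,7-bis(methoxymethoxy)-4-oxo-2-phenylchroman-6-yl]-1-(methoxymethoxy)-2-phenylethyl]-2H-pyran-2,5(6H)-dione | O=C1C=CC(=O)[C@@H](O1)[C@H](OCOC)[C@@H](c1ccccc1)c1c(OCOC)cc2c(c1OCOC)C(=O)C[C@@H](c1ccccc1)O2 | intermediate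
27 | (2S)-6-[(1S,2R)-2-[(2R,3S)-3-hydroxy-6-oxo-3,6-dihydro-2H-pyran-2-yl]-2-(methoxymethoxy)-1-phenylethyl]-5,7-bis(methoxymethoxy)-2-phenylchroman-4-one (5,6-cis) | O=C1C=C[C@H](O)[C@H]([C@H](OCOC)[C@@H](c2ccccc2)c2c(OCOC)cc3c(c2OCOC)C(=O)C[C@@H](c2ccccc2)O3)O1 | intermediate
28 | (2S)-5,7-dihydroxy-6-[(1S,2R)-2-hydroxy-2-[(2R,3S)-3-hydroxy-6-oxo-3,6-dihydro-2H-pyran-2-yl]-1-phenylethyl]-2-phenylchroman-4-one | O=C1C=C[C@H](O)[C@H]([C@H](O)[C@@H](c2ccccc2)c2c(O)cc3c(c2O)C(=O)C[C@@H](c2ccccc2)O3)O1 | target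

**Totals and risks**

Total step count: 19. Longest linear sequence: 19 steps (1 → 28).

Steps most likely to fail:

1. Step 3. The peri 5-OMOM group crowds C4, so carbometalation may be slow (protodeboronation outrunning insertion) or lose facial selectivity. Fallback: form the C4–phenyl bond without a stereocentre and set C8 by hydride delivery. Starting from coumarin 3, oxidative Heck arylation with phenylboronic acid 4 (Pd(OAc)2, 1,10-phenanthroline, O2, DMF, 80 °C) would give 7-(benzyloxy)-5-(methoxymethoxy)-4-phenylcoumarin F1. Copper hydride asymmetric conjugate reduction (Cu(OAc)2·H2O, the DTBM-Segphos antipode that gives the 4S lactone, (EtO)2MeSiH, t-BuOH, toluene, rt) would then return to dihydrocoumarin 5.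

2. Step 15. Attack may proceed through an open Felkin–Anh transition state instead of the magnesium chelate (wrong face at C6), and the basic reagent may enolise the flavanone. Fallback: create C6 by reduction instead of by C–C bond formation. Starting from aldehyde 19, the addition is run without regard to selectivity, and the mixture of 23 and its C6 epimer, the (3R)-furylcarbinol F2, is oxidised (Dess–Martin periodinane, CH2Cl2) to the 2-acylfuran F3. Reduction with KBH(s-Bu)3 in THF at −78 °C should proceed in the Felkin–Anh mode (C7 alkoxy group anti to the incoming hydride) to give the syn alcohol, returning to 23.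

3. Step 18. Hydride may be delivered syn to the side chain, giving the 5,6-trans alcohol. Fallback: invert C5 instead of relying on facial selectivity. Starting from keto-lactone 26, the reduction product in that case is the 5,6-trans alcohol F4. Mitsunobu reaction (4-nitrobenzoic acid, PPh3, DIAD, THF, 0 °C) should give the inverted 5,6-cis 4-nitrobenzoate F5, and mild methanolysis (Et3N, MeOH, 0 °C) would return to 27.

**Further compounds**

F1 | step 3 | 7-(benzyloxy)-5-(methoxymethoxy)-4-phenylcoumarin | O=C1C=C(c2ccccc2)c2c(OCOC)cc(OCc3ccccc3)cc2O1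
F2 | step 15 | (2S)-6-[(1S,2R,3R)-3-(furan-2-yl)-3-hydroxy-2-(methoxymethoxy)-1-phenylpropyl]-5,7-bis(methoxymethoxy)-2-phenylchroman-4-one (C6 epimer of 23) | O[C@@H](c1ccco1)[C@H](OCOC)[C@@H](c1ccccc1)c1c(OCOC)cc2c(c1OCOC)C(=O)C[C@@H](c1ccccc1)O2
F3 | step 15 | (2S)-6-[(1S,2R)-3-(furan-2-yl)-2-(methoxymethoxy)-3-oxo-1-phenylpropyl]-5,7-bis(methoxymethoxy)-2-phenylchroman-4-one | O=C(c1ccco1)[C@H](OCOC)[C@@H](c1ccccc1)c1c(OCOC)cc2c(c1OCOC)C(=O)C[C@@H](c1ccccc1)O2
F4 | step 18 | C5 epimer of 27 (5,6-trans alcohol) | O=C1C=C[C@@H](O)[C@H]([C@H](OCOC)[C@@H](c2ccccc2)c2c(OCOC)cc3c(c2OCOC)C(=O)C[C@@H](c2ccccc2)O3)O1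
F5 | step 18 | 4-nitrobenzoate ester of 27 at the C5 hydroxyl (5,6-cis) | O=C1C=C[C@H](OC(=O)c2ccc(cc2)[N+](=O)[O-])[C@H]([C@H](OCOC)[C@@H](c2ccccc2)c2c(OCOC)cc3c(c2OCOC)C(=O)C[C@@H](c2ccccc2)O3)O1
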